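Compound numbers 1–33 are fixed by the steps below and are used in every section. Compound 13 is the precursor and 16 the product of the key step; 33 is the target.

## The problem

Compound 33 is a pentacycle built on a fully substituted N-alkylpyrrole (N4, C1, C2–H, C3, C9a) that shares its N4–C9a edge with an azepine (N4–C5–C6–C7–C8–C9–C9a) and its C9a–C1 edge with cyclohexane ring B (C9a–C9–C10–C11–C12–C1); an α-methyl-γ-butyrolactone D (C11–O–C14(=O)–C13–C12) is cis-fused to ring B, and a second one, lactone E (O–C18–C19–C20–C21(=O)), hangs from C3 through its carbinol carbon C18. Five of the seven stereocentres are contiguous (C9 to C13): H9 and H10 are trans, the C10 ethyl group is anti to the oxygen on C11, and H11, H12 and H13 are all cis, so the C13 methyl group lies on the concave face of the cis-fused bicycle, where neither enolate methylation nor equilibration would place it. C18 and C20 (cis on lactone E) are insulated from the core by the flat pyrrole, so C18 needs reagent control and can then steer C20. Inside the core the centres can be relayed: one carbinol centre can fix C9 and C10 if the C9–C10 bond is made suprafacially, the C10 ethyl group can then send a reagent to the opposite face of a C11=C12 alkene, and the cis ring fusion exposes the convex face of lactone D for hydrogen delivery to C13. The fragile points are the electron-rich pyrrole (sensitive to acid and electrophilic oxidants, most of all while C3 is unsubstituted or a vinyl group is conjugated to it), the ionisable C18–O bond of a pyrrolyl carbinol ester, the epimerisable lactone α-carbons and any C9 centre that is α to a carbonyl group. The enabling feature is that C9, attached to pyrrole carbon C9a, is bonded to C10 and carries C8, a carbon that can pass through the carboxyl oxidation level, while C12 sits on pyrrole carbon C1. The atoms C9=C8(O)–O–C12–C11=C10 of the enol derivative of a pyrrole-fused δ-lactone with a butenyl group on C12 therefore form a 3-oxa-1,5-diene, whose [3,3] shift closes ring B, delivers C8 as a carboxylic acid and leaves a C11=C12 alkene on which lactone D can be built.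

## Retrosynthesis

**33 from 32.** The C13–H and C20–H bonds and the two hydrogens on C7/C8 are removed, giving the bis(α-methylene) lactone 32 with a C7=C8 alkene. This is preferred to methylation of the lactone enolates, which would put the C13 methyl group on the convex face. Hydrogen delivered from the convex face of lactone D and anti to the pyrrolyl group on lactone E gives both methyl centres, and the same operation saturates the azepine. The forward step must add hydrogen without cleaving the C18–O bond and without moving the exocyclic alkenes into the rings.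

**32 from 28.** The two exocyclic C=CH2 bonds are cut, leading to the unsubstituted bis-lactone 28 and two equivalents of the one-carbon electrophile 29, with 30 and 31 as relay compounds. Treating both lactones alike avoids having to tell their enolates apart. The forward reaction is a twofold enolate Mannich reaction and elimination.

**28 from 26, and 26 from 25.** The C18–O lactone bond and the C18–H bond are cut to give keto ester 26, via hydroxy ester 27. C18 is thus set by a catalyst-controlled ketone reduction, and until then the acyl group deactivates the pyrrole. The C7=C8 bond of 26 is opened to the two terminal alkenes of 25 by a metathesis transform. Placing the ring closure after the cycloaddition of the next paragraph keeps a reactive cycloalkene out of that step.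

**25 from 21.** Lactone D is disconnected at O–C11 (oxygen insertion), C11–C14 and C12–C13. This leads through cyclobutanone 24 and dichlorocyclobutanone 23 to the C11=C12 alkene 21 and the ketene precursor 22. Against hydration of the alkene followed by enolate alkylation, this cut makes both ring-fusion centres in one cis-addition directed by the C10 ethyl group and does not expose C10 to enolisation. Two stereocentres and one ring are removed. The forward cycloaddition must choose the conjugated alkene over two monosubstituted ones and the face anti to the ethyl group.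

**21 from 19 and 20.** The C3–C18 bond is cut by a Friedel–Crafts transform, which brings all four carbons of lactone E in one commercial acid chloride (20). It is done before the ketene chemistry because the free α-position of 19 would otherwise be the most nucleophilic site of the molecule.

**19 from 16.** The C8=CH2 bond is traced back through aldehyde 18 and alcohol 17 to the carboxylic acid 16. The carboxyl carbon becomes C8, and the added methylene is the one later lost in the ring closure. The forward sequence must not epimerise C9.

**16 from 13 (key disconnection).** The C9–C10 bond is cut and the O–C12 bond restored, turning ring B into the pyrrole-fused δ-lactone 13 with a (Z)-butenyl group on the carbinol carbon. The forward reaction goes through silyl ketene acetal 14 and silyl ester 15. Compared with making ring B by alkylation or cycloaddition, this cut trades two stereocentres for one and uses a lactone that is assembled from a simple pyrrole. The forward reaction must be suprafacial and pass through the boat.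

**13 from 12, and 12 from 9 and 10.** The Z alkene comes from alkyne 12 by cis-semihydrogenation. The C12–alkynyl bond and the lactone C–O bond are then cut to aldehyde ester 9 and alkyne 10, via hydroxy ester 11. This puts the only stereocentre of the first half of the route under catalyst control.

**9 from 1, 2 and 3.** The pyrrole is disconnected by a Hantzsch transform to 1, 2 and 3 through enamine 4 and diester 5. The two esters of 5 are told apart by their reactivity: saponification to diacid 6, selective re-esterification of the aliphatic acid to 7, and reduction of the ring carboxyl through acid chloride 8. The N-butenyl group is carried from the first step as the later metathesis partner.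

## Roads not taken

Alternative 1: carbenoid C–H insertion for lactone D. The cut is C12–C13 on a tricycle that already has the pyrrole, ring B and the azepine. In the forward step Rh2(esp)2 (esp = α,α,α′,α′-tetramethyl-1,3-benzenedipropionate) decomposes the α-diazopropionate A1 on the C11 oxygen, and the carbenoid inserts into the cis C12–H bond to give lactone A2.
- Merits: the C12–H bond is activated by the pyrrole, the five-membered insertion makes the cis fusion automatically, and the methyl-bearing carbon arrives with the lactone. Lactone D is finished in fewer operations than in the chosen plan, which needs cycloaddition, oxidation, methylenation and hydrogenation. In this respect Alternative 1 is better.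
- Weak points: α-alkyl diazo esters lose nitrogen with 1,2-hydride shift to acrylates. The tertiary C10–H bond is an equally placed 1,5-competitor. The electron-rich pyrrole can be attacked at C2. C13 is left unassigned in A2, and equilibration would favour the convex methyl group, the wrong one.
- Comparison: the alternative addresses lactone D only. It still needs C9, C10 and a correctly configured C11 alcohol from elsewhere. The chosen plan sets C11 and C12 in one cis-addition, sets C13 kinetically, and provides C9 and C10 through the Claisen step.

Alternative 2: Friedel–Crafts and aza-Michael cascade. The cuts are C9a–C9 and N4–C5. In the forward step Sc(OTf)3 makes the free pyrrole α-carbon of dienone A3 attack the enone β-carbon C9 (6-exo-trig). DBU then adds the N–H to the terminal vinyl ketone carbon C5 (7-endo-trig), giving the 7-oxo compound A4.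
- Merits: two rings and two bonds are made in one flask from an open chain. This is more convergent than the chosen plan, which closes one ring in its key step and needs a separate metathesis for the azepine.
- Weak points: a cross-conjugated divinyl ketone under Lewis acid is set up for Nazarov cyclisation and polymerisation. C9 is controlled only by 1,2-induction from C10. Lactones D and E and the centres C10–C13 must be built on an acyclic chain without a ring template. The ionisable C18–O bond meets Sc(OTf)3. The C7 ketone of A4 has to be removed afterwards in the presence of two lactones.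
- Comparison: the chosen plan sets against this a stereospecific transfer of chirality from one robust carbinol centre, and it carries no functional group that must be deleted later, apart from the methylene lost in the ring closure.

Alternative 3: Hosomi–Sakurai closure of ring B. The cut is C10–C11 together with the lactone C–O bond. In the forward step BF3·OEt2 activates the C11 aldehyde of A5. The γ-carbon C10 of the allylsilane attacks it through a chair-like transition state, and the new hydroxyl lactonises onto the methyl ester to give the 10-vinyl compound A6, which needs only hydrogenation of the vinyl group.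
- Merits: ring B and lactone D form together, and C10 and C11 are set at once. The required all-trans arrangement of C9, C10 and C11 corresponds to an all-equatorial chair, so the stereochemical match is good. The C13 methyl group is in place from the start. For the ring B and lactone D pair this road is at least as short as the chosen one.
- Weak points: the C12 centre of A5 is α to an aldehyde and attached to the pyrrole, so it is configurationally labile. C9, C12 and C13 must each be set independently beforehand. BF3·OEt2 meets the electron-rich pyrrole and the C18–O bond.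
- Comparison: the chosen plan sets against the shorter end-game a precursor with a single stereocentre, and it makes C12 at a stage where it is flanked by a lactone and cannot epimerise.

Key step: step 7

Remark: locants are those of the skeleton defined in "The problem" (C13/C14 in lactone D, C18–C21 in lactone E).
Remark: the Ti(Oi-Pr)4–(S)-BINOL catalyst is assumed to deliver the alkynyl group to the Si face of 9, as it does with aryl aldehydes; if the sense is opposite, (R)-BINOL is used.

## Steps

Step 1
Reactants: 1 dimethyl 3-oxopentanedioate; 2 but-3-en-1-amine; 3 chloroacetaldehyde (50 % aqueous)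
Product: 5 methyl 1-(but-3-en-1-yl)-2-(2-methoxy-2-oxoethyl)-1H-pyrrole-3-carboxylate, via enamino diester 4 (not isolated)
Conditions: 1 + 2, MeOH–H2O, 0 °C → rt; then 3, NaHCO3, rt
Reagents that add atoms: none
Why: Hantzsch pyrrole synthesis: the amine condenses with the ketone of 1 to give enamino ester 4, whose β-carbon adds to the aldehyde of 3 while nitrogen displaces chloride; this is the standard entry to 1-alkyl-3-alkoxycarbonylpyrrole-2-acetates.

Step 2
Reactants: 5 methyl 1-(but-3-en-1-yl)-2-(2-methoxy-2-oxoethyl)-1H-pyrrole-3-carboxylate
Product: 6 1-(but-3-en-1-yl)-2-(carboxymethyl)-1H-pyrrole-3-carboxylic acid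
Conditions: NaOH, MeOH–H2O, reflux; then HCl to pH 3, 0 °C
Reagents that add atoms: sodium hydroxide, [Na+].[OH-]
Why: Saponification of both esters; the ring ester, a vinylogous carbamate, needs reflux, and cold acidification avoids decarboxylation of the pyrrolylacetic acid.

Step 3
Reactants: 6 1-(but-3-en-1-yl)-2-(carboxymethyl)-1H-pyrrole-3-carboxylic acid
Product: 7 1-(but-3-en-1-yl)-2-(2-methoxy-2-oxoethyl)-1H-pyrrole-3-carboxylic acid
Conditions: MeOH, HCl (cat.), rt
Reagents that add atoms: methanol, CO
Why: Fischer esterification discriminates between the two acids: the aliphatic acetic acid esterifies at room temperature, whereas the ring carboxylic acid, conjugated with the pyrrole nitrogen, is not attacked by methanol under these conditions.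

Step 4
Reactants: 7 1-(but-3-en-1-yl)-2-(2-methoxy-2-oxoethyl)-1H-pyrrole-3-carboxylic acid
Product: 9 methyl 2-[1-(but-3-en-1-yl)-3-formyl-1H-pyrrol-2-yl]acetate, via acid chloride 8 (not isolated)
Conditions: 1-chloro-N,N,2-trimethylprop-1-en-1-amine, CH2Cl2, 0 °C → rt; then LiAlH(Ot-Bu)3, THF, −78 °C
Reagents that add atoms: none
Why: Neutral acid chloride formation with an α-chloroenamine, then partial reduction of the acid chloride by the hindered hydride, which leaves the methyl ester untouched at −78 °C; the aldehyde formed is a vinylogous formamide and resists over-reduction.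

Step 5
Reactants: 9 methyl 2-[1-(but-3-en-1-yl)-3-formyl-1H-pyrrol-2-yl]acetate; 10 but-1-yne
Product: 12 (4S)-1-(but-3-en-1-yl)-4-(but-1-yn-1-yl)-4,7-dihydropyrano[4,3-b]pyrrol-6(1H)-one, via hydroxy ester 11 (not isolated)
Conditions: 10, Et2Zn, Cy2NH (cat.), Et2O, rt; (S)-BINOL (20 mol %), Ti(Oi-Pr)4 (50 mol %); then 9, rt; then 40 °C; H2O
Reagents that add atoms: none
Why: Catalytic asymmetric alkynylzinc addition to an aldehyde under Ti(Oi-Pr)4–BINOL control sets the carbinol centre (S) by Si-face attack; the metal alkoxide of 11 then lactonises onto the neighbouring acetate ester (Ti(Oi-Pr)4-mediated transesterification, 6-exo-trig) to give the δ-lactone.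

Step 6
Reactants: 12 (4S)-1-(but-3-en-1-yl)-4-(but-1-yn-1-yl)-4,7-dihydropyrano[4,3-b]pyrrol-6(1H)-one
Product: 13 (4S)-1-(but-3-en-1-yl)-4-[(1Z)-but-1-en-1-yl]-4,7-dihydropyrano[4,3-b]pyrrol-6(1H)-one
Conditions: H2 (1 atm, 1 equiv), Pd/CaCO3–Pb(OAc)2, quinoline, EtOAc, rt
Reagents that add atoms: none
Why: Lindlar-type cis-semihydrogenation adds hydrogen syn to the alkyne and gives the Z alkene; the poisoned catalyst reduces the alkyne much faster than the monosubstituted N-butenyl alkene, and the carbinol centre is not touched.

Step 7
Reactants: 13 (4S)-1-(but-3-en-1-yl)-4-[(1Z)-but-1-en-1-yl]-4,7-dihydropyrano[4,3-b]pyrrol-6(1H)-one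
Product: 16 (6S,7R)-1-(but-3-en-1-yl)-6-ethyl-6,7-dihydro-1H-indole-7-carboxylic acid, via silyl ketene acetal 14 (not isolated), via trimethylsilyl ester 15 (not isolated)
Conditions: LiN(SiMe3)2, Me3SiCl, Et3N, THF, −78 °C → rt; PhMe, 80 °C; then aq. KH2PO4
Reagents that add atoms: none
Why: Ireland–Claisen rearrangement of a lactone silyl ketene acetal (lactone-enolate Claisen carbocyclisation). LiN(SiMe3)2 removes a C9 proton of 13 and Me3SiCl traps the enolate on oxygen as the endocyclic ketene acetal 14, whose atoms C9=C8(OSi)–O–C12–C11=C10 form a 3-oxa-1,5-diene. The concerted suprafacial [3,3] shift makes C9–C10, breaks O–C12 and moves the alkene to C11=C12, giving silyl ester 15 and, after aqueous work-up, acid 16; the closest known reaction type is the rearrangement of silyl ketene acetals of δ-lactones bearing an alkenyl group on the carbinol carbon to cyclohexenecarboxylic acids. Ring B closes as a six-membered carbocycle by this sigmatropic bond formation, and because the pyrrole edge C9a–C1 ties C9 to C12 a chair is impossible, so the array reacts through a boat (bicyclo[2.2.2]-like) transition state. C9 is set by the carbinol centre, since the butenyl group can reach C9 only across the lactone face on which it stands, which turns the 4S centre of 13 into the 7R centre of 16. C10 is set by the alkene geometry within that boat: the Z-ethyl group points toward the pyrrole bridge and ends trans to the carboxyl group, whereas an E alkene would give the cis acid. The step needs complete O-silylation, intact Z geometry and a concerted rather than ionising pathway; the acidity of the pyrrole-activated C9 protons, the cis-semihydrogenation of step 6 and the amine-buffered medium of low polarity are meant to secure these. The driving force is the exchange of a ketene acetal for a carboxylate and a pyrrole-conjugated alkene.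

Step 8
Reactants: 16 (6S,7R)-1-(but-3-en-1-yl)-6-ethyl-6,7-dihydro-1H-indole-7-carboxylic acid
Product: 17 [(6S,7R)-1-(but-3-en-1-yl)-6-ethyl-6,7-dihydro-1H-indol-7-yl]methanol
Conditions: LiAlH4, THF, 0 °C
Reagents that add atoms: none
Why: Hydride reduction of the carboxylic acid to the primary alcohol; the conjugated and terminal alkenes are inert to LiAlH4 and no stereocentre is involved.

Step 9
Reactants: 17 [(6S,7R)-1-(but-3-en-1-yl)-6-ethyl-6,7-dihydro-1H-indol-7-yl]methanol
Product: 18 (6S,7R)-1-(but-3-en-1-yl)-6-ethyl-6,7-dihydro-1H-indole-7-carbaldehyde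
Conditions: (n-Pr)4N[RuO4] (cat.), N-methylmorpholine N-oxide, 4 Å MS, CH2Cl2, 0 °C
Reagents that add atoms: none
Why: Ley oxidation with catalytic (n-Pr)4N[RuO4] works under neutral, non-electrophilic conditions, which should spare the vinylpyrrole and limit enolisation of the C9 aldehyde; the crude aldehyde is used at once.

Step 10
Reactants: 18 (6S,7R)-1-(but-3-en-1-yl)-6-ethyl-6,7-dihydro-1H-indole-7-carbaldehyde
Product: 19 (6S,7R)-1-(but-3-en-1-yl)-7-ethenyl-6-ethyl-6,7-dihydro-1H-indole
Conditions: Ph3PCH3Br, KN(SiMe3)2, THF, −78 → 0 °C
Reagents that add atoms: methyltriphenylphosphonium bromide, C[P+](c1ccccc1)(c1ccccc1)c1ccccc1.[Br-]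
Why: Wittig methylenation; at low temperature the salt-free ylide adds to the aldehyde faster than it deprotonates C9, so the trans arrangement of C9 and C10 should be kept.

Step 11
Reactants: 19 (6S,7R)-1-(but-3-en-1-yl)-7-ethenyl-6-ethyl-6,7-dihydro-1H-indole; 20 methyl 4-chloro-4-oxobutanoate
Product: 21 methyl 4-[(6S,7R)-1-(but-3-en-1-yl)-7-ethenyl-6-ethyl-6,7-dihydro-1H-indol-2-yl]-4-oxobutanoate
Conditions: Et2AlCl, CH2Cl2, −78 → 0 °C
Reagents that add atoms: none
Why: Friedel–Crafts acylation at the only free α-position of the pyrrole (C3 of the skeleton); Et2AlCl activates the acid chloride and removes the hydrogen chloride as ethane, so the acid-labile vinylpyrrole is not protonated.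

Step 12
Reactants: 21 methyl 4-[(6S,7R)-1-(but-3-en-1-yl)-7-ethenyl-6-ethyl-6,7-dihydro-1H-indol-2-yl]-4-oxobutanoate; 22 trichloroacetyl chloride
Product: 23 cis-fused 2,2-dichlorocyclobutanone across C11–C12 of the acylated dihydroindole (carbonyl carbon C14 on C11; CCl2 carbon C13 on C12; both new bonds anti to the C10 ethyl group)
Conditions: Zn–Cu couple, POCl3, Et2O, rt, slow addition of 22
Reagents that add atoms: none
Why: [2+2] cycloaddition of dichloroketene (made from 22 and zinc) to the pyrrole-conjugated alkene; as with styrenes the ketene carbonyl carbon bonds to the nucleophilic terminus C11 and the CCl2 carbon to the cation-stabilising C12, the cis fusion is inherent, and the adjacent C10 ethyl group should direct addition to the opposite face. The acyl group installed in step 11 keeps the pyrrole ring itself from being acylated, and the two monosubstituted alkenes belong to the least reactive class of ketenophiles.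

Step 13
Reactants: 23 cis-fused 2,2-dichlorocyclobutanone across C11–C12 of the acylated dihydroindole
Product: 25 keto ester carrying the cis-fused γ-lactone D (C11–O–C14(=O)–C13H2–C12) beside the N-butenyl group plus the C9 vinyl group, via cyclobutanone 24 (not isolated)
Conditions: Zn, AcOH, rt; filter; then 30 % H2O2, 0 °C
Reagents that add atoms: hydrogen peroxide, OO
Why: Zinc in acetic acid removes both chlorines through the zinc enolate; Baeyer–Villiger oxidation of the strained cyclobutanone then inserts oxygen on the side of the more substituted ring-fusion carbon C11 with retention, giving lactone D with C11 and C12 as in the target. The acylpyrrole ketone and the monosubstituted alkenes do not react with cold hydrogen peroxide in acetic acid.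

Step 14
Reactants: 25 keto ester carrying the cis-fused γ-lactone D, the N-butenyl group and the C9 vinyl group
Product: 26 azepine-closed keto ester (C7=C8 alkene; pyrrole, ring B, lactone D and azepine complete)
Conditions: second-generation Grubbs catalyst (H2IMes)(PCy3)Cl2Ru=CHPh (cat.), CH2Cl2, 40 °C, high dilution
Reagents that add atoms: none
Why: Ring-closing metathesis of the two monosubstituted alkenes forms the seven-membered ring with loss of ethene; the ketone, ester and lactone are tolerated.

Step 15
Reactants: 26 azepine-closed keto ester
Product: 28 bis-lactone with unsubstituted lactones D and E and the (18S) configuration (C7=C8 alkene), via hydroxy ester 27 (not isolated)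
Conditions: (R)-2-methyl-CBS-oxazaborolidine (cat.), catecholborane, PhMe, −78 → −30 °C; MeOH; then DBU (cat.), PhMe, 40 °C
Reagents that add atoms: none
Why: Corey–Bakshi–Shibata reduction: with the pyrrolyl group as the large substituent the (R)-catalyst should give the (18S) carbinol, and catecholborane at low temperature neither hydroborates the alkene nor reduces lactone D. Base then closes lactone E by 5-exo-trig attack of the hydroxyl on the methyl ester, which avoids acid at the ionisable pyrrolyl carbinol.

Step 16
Reactants: 28 bis-lactone with unsubstituted lactones D and E; 29 N,N-dimethylmethyleneiminium iodide (Eschenmoser's salt; two equivalents are consumed, one for each lactone)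
Product: 30 bis-Mannich base (CH2NMe2 on C13 and on C20; configuration at these two carbons unassigned)
Conditions: LiN(i-Pr)2 (2.5 equiv), THF, −78 °C; then 29 (2.5 equiv), −78 °C → rt
Reagents that add atoms: N,N-dimethylmethyleneiminium iodide (the second equivalent of 29), C=[N+](C)C.[I-]
Why: Twofold lithium enolate formation and Mannich reaction, each enolate taking up one equivalent of the iminium salt; both lactones have only their α-CH2 as acidic site, and the two new centres are removed in the next step.

Step 17
Reactants: 30 bis-Mannich base
Product: 32 bis(α-methylene) lactone (C13=CH2 and C20=CH2; C7=C8 alkene), via bis-ammonium diiodide 31 (not isolated)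
Conditions: MeI, MeOH, rt; then DBU, CH2Cl2, rt
Reagents that add atoms: none
Why: Exhaustive N-methylation followed by base-induced elimination of trimethylamine (E1cB) is the standard way to α-methylene lactones from Mannich bases.

Step 18
Reactants: 32 bis(α-methylene) lactone
Product: 33 CNP0232452.6 (target)
Conditions: H2 (3 atm), RhCl(PPh3)3 (cat.), PhH–EtOH, rt
Reagents that add atoms: none
Why: Homogeneous hydrogenation adds hydrogen syn to all three alkenes: at C13 from the convex face of the cis-fused lactone D, which puts the methyl group on the concave face (H13 cis to H12), and at C20 from the face opposite the pyrrolyl group, which gives the cis lactone E. The neutral catalyst RhCl(PPh3)3 is chosen to avoid hydrogenolysis of the C18–O bond and migration of the exocyclic alkenes.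

## Compound list

1 | dimethyl 3-oxopentanedioate (dimethyl 1,3-acetonedicarboxylate) | COC(=O)CC(=O)CC(=O)OC | starting material
2 | but-3-en-1-amine | C=CCCN | starting material
3 | chloroacetaldehyde | ClCC=O | starting material
4 | dimethyl (2Z)-3-(but-3-en-1-ylamino)pent-2-enedioate | C=CCCN/C(CC(=O)OC)=C\C(=O)OC | intermediate
5 | methyl 1-(but-3-en-1-yl)-2-(2-methoxy-2-oxoethyl)-1H-pyrrole-3-carboxylate | COC(=O)Cc1c(C(=O)OC)ccn1CCC=C | intermediate
6 | 1-(but-3-en-1-yl)-2-(carboxymethyl)-1H-pyrrole-3-carboxylic acid | OC(=O)Cc1c(C(=O)O)ccn1CCC=C | intermediate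
7 | 1-(but-3-en-1-yl)-2-(2-methoxy-2-oxoethyl)-1H-pyrrole-3-carboxylic acid | COC(=O)Cc1c(C(=O)O)ccn1CCC=C | intermediate
8 | methyl 2-[1-(but-3-en-1-yl)-3-(chlorocarbonyl)-1H-pyrrol-2-yl]acetate | COC(=O)Cc1c(C(Cl)=O)ccn1CCC=C | intermediate
9 | methyl 2-[1-(but-3-en-1-yl)-3-formyl-1H-pyrrol-2-yl]acetate | COC(=O)Cc1c(C=O)ccn1CCC=C | intermediate
10 | but-1-yne | CCC#C | starting material
11 | methyl 2-{1-(but-3-en-1-yl)-3-[(1S)-1-hydroxypent-2-yn-1-yl]-1H-pyrrol-2-yl}acetate | CCC#C[C@H](O)c1ccn(CCC=C)c1CC(=O)OC | intermediate
12 | (4S)-1-(but-3-en-1-yl)-4-(but-1-yn-1-yl)-4,7-dihydropyrano[4,3-b]pyrrol-6(1H)-one | CCC#C[C@@H]1OC(=O)Cc2c1ccn2CCC=C | intermediate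
13 | (4S)-1-(but-3-en-1-yl)-4-[(1Z)-but-1-en-1-yl]-4,7-dihydropyrano[4,3-b]pyrrol-6(1H)-one | CC/C=C\[C@@H]1OC(=O)Cc2c1ccn2CCC=C | intermediate
14 | (4S)-1-(but-3-en-1-yl)-4-[(1Z)-but-1-en-1-yl]-6-(trimethylsilyloxy)-1,4-dihydropyrano[4,3-b]pyrrole | CC/C=C\[C@@H]1OC(O[Si](C)(C)C)=Cc2c1ccn2CCC=C | intermediate
15 | trimethylsilyl (6S,7R)-1-(but-3-en-1-yl)-6-ethyl-6,7-dihydro-1H-indole-7-carboxylate | CC[C@H]1C=Cc2ccn(CCC=C)c2[C@@H]1C(=O)O[Si](C)(C)C | intermediate
16 | (6S,7R)-1-(but-3-en-1-yl)-6-ethyl-6,7-dihydro-1H-indole-7-carboxylic acid | CC[C@H]1C=Cc2ccn(CCC=C)c2[C@@H]1C(=O)O | intermediate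
17 | [(6S,7R)-1-(but-3-en-1-yl)-6-ethyl-6,7-dihydro-1H-indol-7-yl]methanol | CC[C@H]1C=Cc2ccn(CCC=C)c2[C@@H]1CO | intermediate
18 | (6S,7R)-1-(but-3-en-1-yl)-6-ethyl-6,7-dihydro-1H-indole-7-carbaldehyde | CC[C@H]1C=Cc2ccn(CCC=C)c2[C@@H]1C=O | intermediate
19 | (6S,7R)-1-(but-3-en-1-yl)-7-ethenyl-6-ethyl-6,7-dihydro-1H-indole | CC[C@H]1C=Cc2ccn(CCC=C)c2[C@@H]1C=C | intermediate
20 | methyl 4-chloro-4-oxobutanoate | COC(=O)CCC(Cl)=O | starting material
21 | methyl 4-[(6S,7R)-1-(but-3-en-1-yl)-7-ethenyl-6-ethyl-6,7-dihydro-1H-indol-2-yl]-4-oxobutanoate | CC[C@H]1C=Cc2cc(C(=O)CCC(=O)OC)n(CCC=C)c2[C@@H]1C=C | intermediate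
22 | trichloroacetyl chloride | ClC(Cl)(Cl)C(Cl)=O | starting material
23 | cis-fused 2,2-dichlorocyclobutanone across C11–C12 of the acylated dihydroindole (C14=O on C11, C13Cl2 on C12, anti to the C10 ethyl group) | CC[C@H]1[C@@H]2C(=O)C(Cl)(Cl)[C@@H]2c2cc(C(=O)CCC(=O)OC)n(CCC=C)c2[C@@H]1C=C | intermediate
24 | cis-fused cyclobutanone (dechlorinated 23) | CC[C@H]1[C@@H]2C(=O)C[C@@H]2c2cc(C(=O)CCC(=O)OC)n(CCC=C)c2[C@@H]1C=C | intermediate
25 | keto ester carrying the cis-fused γ-lactone D, the N-butenyl group and the C9 vinyl group | CC[C@H]1[C@@H]2OC(=O)C[C@@H]2c2cc(C(=O)CCC(=O)OC)n(CCC=C)c2[C@@H]1C=C | intermediate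
26 | azepine-closed keto ester (C7=C8 alkene) | CC[C@H]1[C@@H]2OC(=O)C[C@@H]2c2cc(C(=O)CCC(=O)OC)n3c2[C@@H]1C=CCC3 | intermediate
27 | (18S)-hydroxy ester of 26 | CC[C@H]1[C@@H]2OC(=O)C[C@@H]2c2cc([C@@H](O)CCC(=O)OC)n3c2[C@@H]1C=CCC3 | intermediate
28 | bis-lactone (lactones D and E without methyl groups, 18S, C7=C8 alkene) | CC[C@H]1[C@@H]2OC(=O)C[C@@H]2c2cc([C@@H]3CCC(=O)O3)n3c2[C@@H]1C=CCC3 | intermediate
29 | N,N-dimethylmethyleneiminium iodide | C=[N+](C)C.[I-] | starting material
30 | bis-Mannich base (CH2NMe2 on C13 and C20, these two centres unassigned) | CC[C@H]1[C@@H]2OC(=O)C(CN(C)C)[C@@H]2c2cc([C@@H]3CC(CN(C)C)C(=O)O3)n3c2[C@@H]1C=CCC3 | intermediate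
31 | bis(trimethylammoniomethyl) diiodide of 30 | CC[C@H]1[C@@H]2OC(=O)C(C[N+](C)(C)C)[C@@H]2c2cc([C@@H]3CC(C[N+](C)(C)C)C(=O)O3)n3c2[C@@H]1C=CCC3.[I-].[I-] | intermediate
32 | bis(α-methylene) lactone (C13=CH2, C20=CH2, C7=C8) | CC[C@H]1[C@@H]2OC(=O)C(=C)[C@@H]2c2cc([C@@H]3CC(=C)C(=O)O3)n3c2[C@@H]1C=CCC3 | intermediate
33 | CNP0232452.6 | CC[C@H]1[C@@H]2OC(=O)[C@H](C)[C@@H]2c2cc([C@@H]3C[C@H](C)C(=O)O3)n3c2[C@@H]1CCCC3 | target

## Step count and least certain steps

Total step count: 18. Longest linear sequence: 18 steps (from 1, 2 and 3 to 33).

**Step 7 (key step).** The boat forces the Z-ethyl group over the pyrrole bridge, so the rearrangement may be slow. Ionisation of the O–C12 bond, which is both pyrrolyl and allylic, could then compete and erode the transfer of chirality or isomerise the alkene.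

The fallback keeps the Claisen disconnection but uses the unhindered E alkene with the opposite carbinol configuration. It sets out from aldehyde 9. An (E)-but-1-enylzinc reagent, made from 10 by hydrozirconation with Cp2Zr(H)Cl and transmetalation with Me2Zn, is added in the presence of the enantiomer of a chiral amino alcohol ligand that directs it to the Re face; this gives methyl 2-{1-(but-3-en-1-yl)-3-[(1R,2E)-1-hydroxypent-2-en-1-yl]-1H-pyrrol-2-yl}acetate F1. Ti(Oi-Pr)4-catalysed lactonisation gives the (4R)-E-butenyl lactone F2. Under the conditions of step 7, F2 passes through its silyl ketene acetal F3 and the cis silyl ester F4 to the cis acid F5, (6S,7S). Esterification with trimethylsilyldiazomethane gives the cis methyl ester F6. Equilibration at C7 with NaOMe in MeOH should favour the trans methyl ester F7, in which both substituents can be pseudoaxial and free of strain against the N-substituent; this preference is expected, not assured. LiAlH4 reduces F7 to alcohol 17, where the route is rejoined.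

**Step 5.** The aldehyde of 9 is a vinylogous formamide and a poor electrophile. The addition may be slow, and a slow catalysed pathway invites ethyl transfer and loss of enantioselectivity.

The fallback sets out from acid chloride 8. Copper-free, palladium-catalysed acylation of 10 (PdCl2(PPh3)2, Et3N; Sonogashira-type coupling of an acid chloride) gives methyl 2-[1-(but-3-en-1-yl)-3-(pent-2-ynoyl)-1H-pyrrol-2-yl]acetate F8. Midland reduction with the antipode of Alpine-Borane that treats the alkynyl group as the small substituent gives hydroxy ester 11. Ti(Oi-Pr)4-catalysed lactonisation then returns to 12.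

**Step 12.** The acyl group lowers the nucleophilicity of the C11=C12 alkene. Cycloaddition at the two monosubstituted alkenes may then compete, and a pseudoaxial C9 vinyl group may weaken the facial preference set by the ethyl group.

The fallback reverses the order of the two lactone constructions, so that the ketene meets an electron-rich alkene whose pyrrole α-position is blocked by an sp3 carbon. It sets out from 21. The reduction and lactonisation of step 15 are applied to 21; they give the (4S)-hydroxy ester F9 and then the triene lactone F10, (5S)-5-[(6S,7R)-1-(but-3-en-1-yl)-7-ethenyl-6-ethyl-6,7-dihydro-1H-indol-2-yl]dihydrofuran-2(3H)-one. Dichloroketene generated from dichloroacetyl chloride and Et3N, a method that adds only to activated alkenes, gives dichlorocyclobutanone F11. Zinc with NH4Cl in MeOH gives cyclobutanone F12. Nucleophilic Baeyer–Villiger oxidation (t-BuOOH, aqueous NaOH, THF, 0 °C, buffered acidification) gives the bis-lactone triene F13. Ring-closing metathesis as in step 14 returns to 28.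

**Step 15.** Hydride transfer to the acylpyrrole carbonyl, a doubly vinylogous amide, may be sluggish. The product carbinol can ionise, which would cost configuration at C18 or lead to loss of the oxygen.

The fallback replaces asymmetric catalysis by separation and recycling. It sets out from 26. Reduction with NaBH4 and CeCl3 in MeOH at low temperature gives hydroxy ester 27 together with its C18 epimer, the (18R)-hydroxy ester F14. These are diastereomers, because the core is enantiopure, and are separated. Hydroxy ester 27 is lactonised with DBU to 28. F14 is re-oxidised with MnO2, which is selective for the pyrrolyl carbinol, to 26 and recycled.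

**Step 18.** The exocyclic alkenes may migrate into the lactone rings before they are reduced, giving butenolides that resist hydrogenation and lose the stereochemical handle. The 1,3-induction at C20 may also be modest.

The fallback sets out from 32. Conjugate reduction with [(Ph3P)CuH]6 in wet toluene reduces only the two enoates. The copper enolates are protonated from the convex face at C13 and anti to the pyrrolyl group at C20, giving the 7,8-didehydro compound F15. Diimide (p-toluenesulfonyl hydrazide, NaOAc) then saturates C7=C8 and gives 33.

## Further compounds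

F1 | step 7 | methyl 2-{1-(but-3-en-1-yl)-3-[(1R,2E)-1-hydroxypent-2-en-1-yl]-1H-pyrrol-2-yl}acetate | CC/C=C/[C@@H](O)c1ccn(CCC=C)c1CC(=O)OC
F2 | step 7 | (4R)-1-(but-3-en-1-yl)-4-[(1E)-but-1-en-1-yl]-4,7-dihydropyrano[4,3-b]pyrrol-6(1H)-one | CC/C=C/[C@H]1OC(=O)Cc2c1ccn2CCC=C
F3 | step 7 | (4R)-1-(but-3-en-1-yl)-4-[(1E)-but-1-en-1-yl]-6-(trimethylsilyloxy)-1,4-dihydropyrano[4,3-b]pyrrole | CC/C=C/[C@H]1OC(O[Si](C)(C)C)=Cc2c1ccn2CCC=C
F4 | step 7 | trimethylsilyl (6S,7S)-1-(but-3-en-1-yl)-6-ethyl-6,7-dihydro-1H-indole-7-carboxylate | CC[C@H]1C=Cc2ccn(CCC=C)c2[C@H]1C(=O)O[Si](C)(C)C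
F5 | step 7 | (6S,7S)-1-(but-3-en-1-yl)-6-ethyl-6,7-dihydro-1H-indole-7-carboxylic acid | CC[C@H]1C=Cc2ccn(CCC=C)c2[C@H]1C(=O)O
F6 | step 7 | methyl (6S,7S)-1-(but-3-en-1-yl)-6-ethyl-6,7-dihydro-1H-indole-7-carboxylate | CC[C@H]1C=Cc2ccn(CCC=C)c2[C@H]1C(=O)OC
F7 | step 7 | methyl (6S,7R)-1-(but-3-en-1-yl)-6-ethyl-6,7-dihydro-1H-indole-7-carboxylate | CC[C@H]1C=Cc2ccn(CCC=C)c2[C@@H]1C(=O)OC
F8 | step 5 | methyl 2-[1-(but-3-en-1-yl)-3-(pent-2-ynoyl)-1H-pyrrol-2-yl]acetate | CCC#CC(=O)c1ccn(CCC=C)c1CC(=O)OC
F9 | step 12 | methyl (4S)-4-[(6S,7R)-1-(but-3-en-1-yl)-7-ethenyl-6-ethyl-6,7-dihydro-1H-indol-2-yl]-4-hydroxybutanoate | CC[C@H]1C=Cc2cc([C@@H](O)CCC(=O)OC)n(CCC=C)c2[C@@H]1C=C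
F10 | step 12 | (5S)-5-[(6S,7R)-1-(but-3-en-1-yl)-7-ethenyl-6-ethyl-6,7-dihydro-1H-indol-2-yl]dihydrofuran-2(3H)-one | CC[C@H]1C=Cc2cc([C@@H]3CCC(=O)O3)n(CCC=C)c2[C@@H]1C=C
F11 | step 12 | cis-fused 2,2-dichlorocyclobutanone adduct of F10 (C14=O on C11, C13Cl2 on C12, anti to the C10 ethyl group) | CC[C@H]1[C@@H]2C(=O)C(Cl)(Cl)[C@@H]2c2cc([C@@H]3CCC(=O)O3)n(CCC=C)c2[C@@H]1C=C
F12 | step 12 | cis-fused cyclobutanone (dechlorinated F11) | CC[C@H]1[C@@H]2C(=O)C[C@@H]2c2cc([C@@H]3CCC(=O)O3)n(CCC=C)c2[C@@H]1C=C
F13 | step 12 | bis-lactone with N-butenyl and C9-vinyl groups | CC[C@H]1[C@@H]2OC(=O)C[C@@H]2c2cc([C@@H]3CCC(=O)O3)n(CCC=C)c2[C@@H]1C=C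
F14 | step 15 | (18R)-hydroxy ester, C18 epimer of 27 | CC[C@H]1[C@@H]2OC(=O)C[C@@H]2c2cc([C@H](O)CCC(=O)OC)n3c2[C@@H]1C=CCC3
F15 | step 18 | 7,8-didehydro derivative of 33 | CC[C@H]1[C@@H]2OC(=O)[C@H](C)[C@@H]2c2cc([C@@H]3C[C@H](C)C(=O)O3)n3c2[C@@H]1C=CCC3
A1 | alternative 1 | C11 α-diazopropionate of the tricyclic C3 keto ester | CC[C@H]1[C@H](OC(=O)C(C)=[N+]=[N-])Cc2cc(C(=O)C[C@H](C)C(=O)OC)n3c2[C@@H]1CCCC3
A2 | alternative 1 | tetracyclic lactone with the C3 keto ester (C13 unassigned) | CC[C@H]1[C@@H]2OC(=O)C(C)[C@@H]2c2cc(C(=O)C[C@H](C)C(=O)OC)n3c2[C@@H]1CCCC3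
A3 | alternative 2 | N–H pyrrole carrying lactones D and E and the C9=C8–C7(=O)–C6=C5 dienone chain | CC[C@H](/C=C/C(=O)C=C)[C@@H]1OC(=O)[C@H](C)[C@@H]1c1cc([C@@H]2C[C@H](C)C(=O)O2)[nH]c1
A4 | alternative 2 | 7-oxo derivative of 33 | CC[C@H]1[C@@H]2OC(=O)[C@H](C)[C@@H]2c2cc([C@@H]3C[C@H](C)C(=O)O3)n3c2[C@@H]1CC(=O)CC3
A5 | alternative 3 | pyrroloazepine with the C9 allylsilane, the C11 aldehyde and the C13 methyl ester | C[Si](C)(C)C/C=C/[C@H]1CCCCn2c([C@@H]3C[C@H](C)C(=O)O3)cc([C@H](C=O)[C@@H](C)C(=O)OC)c12
A6 | alternative 3 | 10-vinyl analogue of 33 | C=C[C@H]1[C@@H]2OC(=O)[C@H](C)[C@@H]2c2cc([C@@H]3C[C@H](C)C(=O)O3)n3c2[C@@H]1CCCC3
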